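**Retrosynthetic overview**
1. Feature: in the oxolane ring (O1, C2 aryl, C3 CH2OH, C4, C5), C5 is a CH2 bound to O1 and can therefore carry a stabilised radical. The unit C4–Cα(OH)Ar is a styrene to which carbon and water have been added.
2. Key disconnection: C4–C5 and Cα–OH are made together. Carbinol 19 comes from the N-(acyloxy)phthalimide 15 of the O1-linked glycolic acid by photoredox decarboxylation, 5-exo-trig closure of the only ring, and capture of the Cα cation by water.
3. Before: 15 comes from alcohol 11, bromoacetic acid and N-hydroxyphthalimide. 11 comes from an auxiliary-controlled anti aldol of styrylacetyl imide 7 with O-benzylvanillin 1, which fixes C2 and C3 (anti in the chain, cis in the ring).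
4. After: both Cα epimers of 19 converge on ketone 20, a CBS reduction sets αS (21), and desilylation and hydrogenolysis give 23.

Key step: step 8

Notation: Ar = 4-benzyloxy-3-methoxyphenyl. Ring atoms are O1, C2 (aryl), C3 (CH2O), C4 (side chain with carbinol carbon Cα) and C5 (CH2). The target is (2S,3S,4R,αS), that is 2,3-cis and 3,4-trans.

Assumption: the MgCl2-catalysed anti aldol is taken to follow the chelated (Z)-enolate model, with the aldehyde entering opposite the benzyl group as in enolate alkylation. This calls for the (S)-auxiliary. If the sense proved to be the reverse, the (R)-auxiliary would be used and nothing else would change.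

**Step 1**
Reactants: 1 4-benzyloxy-3-methoxybenzaldehyde; 2 (2-carboxyethyl)triphenylphosphonium bromide
Product: 4 (E)-4-Ar-but-3-enoic acid, via ylide carboxylate 3 (not isolated)
Conditions: KOtBu (2.3 equiv), THF, 0 °C to rt; then 1 M HCl, 0 °C
Reagents that add atoms: none
Why: Wittig olefination, in which a ylide carrying a carboxylate gives the (E)-alkene with aromatic aldehydes, and conjugation with the arene keeps the double bond in the β,γ-position.

**Step 2**
Reactants: 4 (E)-4-Ar-but-3-enoic acid; 5 (S)-4-benzyloxazolidin-2-one
Product: 7 (S)-4-benzyl-3-[(E)-4-Ar-but-3-enoyl]oxazolidin-2-one, via mixed pivalic anhydride 6 (not isolated)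
Conditions: PivCl, Et3N, THF, −20 °C; then 5, LiCl, −20 °C to rt
Reagents that add atoms: pivaloyl chloride, CC(C)(C)C(=O)Cl (its atoms stay only in 6)
Why: N-acylation of the auxiliary through the mixed anhydride with LiCl activation needs no strong base and forms no ketene, so the alkene neither migrates nor isomerises.

**Step 3**
Reactants: 7 styrylacetyl imide; 1 4-benzyloxy-3-methoxybenzaldehyde
Product: 9 (4S)-4-benzyl-3-{(2R,3E)-4-Ar-2-[(S)-Ar(hydroxy)methyl]but-3-enoyl}oxazolidin-2-one, via silyl ether 8 (not isolated)
Conditions: MgCl2 (0.2 equiv), Et3N (2 equiv), TMSCl (1.5 equiv), EtOAc, 23 °C; then citric acid (cat.), MeOH, 0 °C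
Reagents that add atoms: chlorotrimethylsilane, C[Si](C)(C)Cl (its atoms stay only in 8)
Why: magnesium-halide-catalysed direct anti aldol reaction, in which soft enolisation gives the chelated (Z)-enolate, this attacks the non-enolisable aldehyde through its α-carbon on the face away from the benzyl group via a boat-like transition state, silylation of the aldolate releases the catalyst, and the anti pair so formed (ring C3 and C2) is the cis pair of the later oxolane.

**Step 4**
Reactants: 9 anti aldol
Product: 10 (1S,2S,3E)-1,4-di-Ar-2-(hydroxymethyl)but-3-en-1-ol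
Conditions: LiBH4, THF–Et2O, 0 °C; aq. NH4Cl
Reagents that add atoms: none
Why: reductive cleavage of the imide by hydride attack at the exocyclic carbonyl frees the auxiliary for reuse and touches neither the stereocentres nor the styrene.

**Step 5**
Reactants: 10 diol
Product: 11 (1S,2S,3E)-1,4-di-Ar-2-[(triisopropylsilyloxy)methyl]but-3-en-1-ol
Conditions: TIPSCl (1.05 equiv), imidazole, DMF, 0 °C to rt
Reagents that add atoms: chlorotriisopropylsilane, CC(C)[Si](Cl)(C(C)C)C(C)C
Why: selective silylation of the primary hydroxyl on steric grounds, with TIPS preferred to TBS because it does not migrate to the neighbouring alkoxide in step 6 and its bulk strengthens the facial bias in step 8.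

**Step 6**
Reactants: 11 secondary alcohol; 12 bromoacetic acid
Product: 13 2-{[(1S,2S,3E)-1,4-di-Ar-2-(triisopropylsilyloxymethyl)but-3-enyl]oxy}acetic acid
Conditions: NaH (3.5 equiv), 12 (1.5 equiv), THF–DMF 4:1, 0 °C to rt; then cold 0.5 M HCl to pH 4
Reagents that add atoms: none
Why: Williamson etherification with the carboxylate salt of the halide gives the glycolic acid ether directly, with no ester to exchange or saponify, and the C2–O bond is not involved, so C2 keeps its configuration.

**Step 7**
Reactants: 13 glycolic acid ether; 14 N-hydroxyphthalimide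
Product: 15 N-phthalimidoyl 2-{[(1S,2S,3E)-1,4-di-Ar-2-(triisopropylsilyloxymethyl)but-3-enyl]oxy}acetate
Conditions: DIC, DMAP (cat.), CH2Cl2, 0 °C to rt; short silica plug
Reagents that add atoms: none
Why: Steglich-type carbodiimide esterification gives the redox-active ester under neutral conditions that spare the silyl ether, the benzylic ether and the styrene.

**Step 8**
Reactants: 15 N-(acyloxy)phthalimide
Product: 19 (2S,3S,4R)-2-Ar-4-[Ar(hydroxy)methyl]-3-(triisopropylsilyloxymethyl)oxolane as both Cα epimers, via alkoxymethyl radical 16 (not isolated), via benzylic radical 17 (not isolated), via benzylic cation 18 (not isolated)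
Conditions: fac-Ir(ppy)3 (1 mol %), acetone–H2O 9:1 (0.01 M), 450 nm LEDs, 20–25 °C, Ar
Reagents that add atoms: water, O
Why: Proposed new method: excited fac-Ir(ppy)3 reduces the phthalimide ester, N–O cleavage and loss of CO2 give the nucleophilic radical 16 at C5, this adds to C4 of the styrene, and the p-alkoxybenzyl radical 17 is oxidised by the tetravalent iridium complex to cation 18, which water captures, so the sequence is redox neutral. The closest known reaction type is the intermolecular three-component photoredox oxyalkylation of styrenes with N-(acyloxy)phthalimides and water, and the ring closure alone has its analogue in tin hydride cyclisations of alkoxymethyl radicals; joining the two in one intramolecular event is new. The oxolane closes 5-exo-trig (C5 on C4), which is favoured over 6-endo by overlap and because only the exo mode leaves a benzylic radical. C4 is controlled by C3: in the chair-like 5-hexenyl transition state the CH2OTIPS group next to the alkene lies pseudo-equatorial and so ends trans to the new Cα branch, the cis-related C2 aryl group is then pseudo-axial and faces only hydrogens on C5 and C4, and the alternative leads to a crowded all-cis oxolane. Cα is not relied on, because in the conformer of 18 with least allylic 1,3-strain (C4–H in the cation plane, toward the arene) water should enter opposite C3, which points to the αR epimer, so 19 is carried on as the mixture and Cα is set in steps 9 and 10. The step needs ring closure to outrun oxidation of 16 to an oxocarbenium ion and intermolecular addition, which the minute stationary concentration of tetravalent iridium, the activated styrene and high dilution secure, while the 3,4-trans geometry keeps the silyl ether oxygen and the C2 arene out of reach of 18.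

**Step 9**
Reactants: 19 carbinol (both Cα epimers)
Product: 20 Ar [(3R,4S,5S)-5-Ar-4-(triisopropylsilyloxymethyl)oxolan-3-yl] ketone
Conditions: Pr4N[RuO4] (5 mol %), NMO (1.5 equiv), 4 Å MS, CH2Cl2, rt
Reagents that add atoms: none
Why: Ley–Griffith oxidation under neutral conditions merges both epimers into one aryl ketone, and C4, now α to the carbonyl, already holds the more stable arrangement trans to C3, so enolisation cannot harm it.

**Step 10**
Reactants: 20 ketone
Product: 21 (2S,3S,4R)-2-Ar-4-[(S)-Ar(hydroxy)methyl]-3-(triisopropylsilyloxymethyl)oxolane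
Conditions: (R)-2-methyl-CBS-oxazaborolidine (0.3 equiv), BH3·SMe2 (1.0 equiv), THF, −20 °C; MeOH quench
Reagents that add atoms: none
Why: Corey–Bakshi–Shibata reduction, in which the (R)-catalyst treats the aryl group as the large substituent and delivers hydride to the face that gives the (S)-carbinol, and the Felkin–Anh model (C3 anti to hydride, C5 next to the carbonyl oxygen) favours the same face, so catalyst and substrate are matched.

**Step 11**
Reactants: 21 (αS)-carbinol
Product: 22 (2S,3S,4R)-2-Ar-4-[(S)-Ar(hydroxy)methyl]-3-(hydroxymethyl)oxolane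
Conditions: TBAF (1.2 equiv), THF, 0 °C to rt
Reagents that add atoms: none
Why: fluoride-driven Si–O cleavage is done while the phenols are still masked, so no p-hydroxybenzylic alcohol is exposed to basic fluoride.

**Step 12**
Reactants: 22 bis(benzyl ether) diol
Product: 23 (2S,3S,4R)-2-(4-hydroxy-3-methoxyphenyl)-3-(hydroxymethyl)-4-[(S)-hydroxy(4-hydroxy-3-methoxyphenyl)methyl]oxolane (target)
Conditions: H2 (1 atm), Pd/C (10 wt %), EtOAc–EtOH, rt, stopped after uptake of 2 equiv H2
Reagents that add atoms: none
Why: catalytic hydrogenolysis cleaves aryl benzyl ethers much faster than the secondary benzylic C–O bonds at C2 and Cα in a neutral, acid-free medium, and no stereocentre is involved.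

**Compound list**
1 | 4-benzyloxy-3-methoxybenzaldehyde | COc1cc(C=O)ccc1OCc1ccccc1 | starting material
2 | (2-carboxyethyl)triphenylphosphonium bromide | OC(=O)CC[P+](c1ccccc1)(c1ccccc1)c1ccccc1.[Br-] | starting material
3 | potassium 3-(triphenylphosphoranylidene)propanoate | [K+].[O-]C(=O)CC=P(c1ccccc1)(c1ccccc1)c1ccccc1 | intermediate
4 | (E)-4-(4-benzyloxy-3-methoxyphenyl)but-3-enoic acid | OC(=O)C/C=C/c1ccc(OCc2ccccc2)c(OC)c1 | intermediate
5 | (S)-4-benzyloxazolidin-2-one | O=C1N[C@@H](Cc2ccccc2)CO1 | starting material
6 | mixed pivalic anhydride of 4 | CC(C)(C)C(=O)OC(=O)C/C=C/c1ccc(OCc2ccccc2)c(OC)c1 | intermediate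
7 | (S)-4-benzyl-3-[(E)-4-Ar-but-3-enoyl]oxazolidin-2-one | O=C(C/C=C/c1ccc(OCc2ccccc2)c(OC)c1)N1C(=O)OC[C@@H]1Cc1ccccc1 | intermediate
8 | trimethylsilyl ether of anti aldol 9 | C[Si](C)(C)O[C@H](c1ccc(OCc2ccccc2)c(OC)c1)[C@H](C(=O)N1C(=O)OC[C@@H]1Cc1ccccc1)/C=C/c1ccc(OCc2ccccc2)c(OC)c1 | intermediate
9 | anti aldol, acyl C2 R, carbinol S | O[C@H](c1ccc(OCc2ccccc2)c(OC)c1)[C@H](C(=O)N1C(=O)OC[C@@H]1Cc1ccccc1)/C=C/c1ccc(OCc2ccccc2)c(OC)c1 | intermediate
10 | (1S,2S,3E)-1,4-di-Ar-2-(hydroxymethyl)but-3-en-1-ol | O[C@H](c1ccc(OCc2ccccc2)c(OC)c1)[C@H](CO)/C=C/c1ccc(OCc2ccccc2)c(OC)c1 | intermediate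
11 | primary TIPS ether of 10 | O[C@H](c1ccc(OCc2ccccc2)c(OC)c1)[C@H](CO[Si](C(C)C)(C(C)C)C(C)C)/C=C/c1ccc(OCc2ccccc2)c(OC)c1 | intermediate
12 | bromoacetic acid | OC(=O)CBr | starting material
13 | O1-linked glycolic acid ether | OC(=O)CO[C@H](c1ccc(OCc2ccccc2)c(OC)c1)[C@H](CO[Si](C(C)C)(C(C)C)C(C)C)/C=C/c1ccc(OCc2ccccc2)c(OC)c1 | intermediate
14 | N-hydroxyphthalimide | ON1C(=O)c2ccccc2C1=O | starting material
15 | N-(acyloxy)phthalimide, key-step precursor | O=C(CO[C@H](c1ccc(OCc2ccccc2)c(OC)c1)[C@H](CO[Si](C(C)C)(C(C)C)C(C)C)/C=C/c1ccc(OCc2ccccc2)c(OC)c1)ON1C(=O)c2ccccc2C1=O | intermediate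
16 | C5 alkoxymethyl radical | [CH2]O[C@H](c1ccc(OCc2ccccc2)c(OC)c1)[C@H](CO[Si](C(C)C)(C(C)C)C(C)C)/C=C/c1ccc(OCc2ccccc2)c(OC)c1 | intermediate
17 | Cα benzylic radical, ring closed | COc1cc(ccc1OCc1ccccc1)[CH][C@H]2CO[C@H](c3ccc(OCc4ccccc4)c(OC)c3)[C@@H]2CO[Si](C(C)C)(C(C)C)C(C)C | intermediate
18 | Cα benzylic cation | COc1cc(ccc1OCc1ccccc1)[CH+][C@H]2CO[C@H](c3ccc(OCc4ccccc4)c(OC)c3)[C@@H]2CO[Si](C(C)C)(C(C)C)C(C)C | intermediate
19 | protected carbinol, C2, C3 and C4 defined, both Cα epimers | COc1cc(ccc1OCc1ccccc1)C(O)[C@H]2CO[C@H](c3ccc(OCc4ccccc4)c(OC)c3)[C@@H]2CO[Si](C(C)C)(C(C)C)C(C)C | intermediate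
20 | aryl oxolanyl ketone | COc1cc(ccc1OCc1ccccc1)C(=O)[C@H]2CO[C@H](c3ccc(OCc4ccccc4)c(OC)c3)[C@@H]2CO[Si](C(C)C)(C(C)C)C(C)C | intermediate
21 | protected target, single (αS) epimer | COc1cc(ccc1OCc1ccccc1)[C@@H](O)[C@H]2CO[C@H](c3ccc(OCc4ccccc4)c(OC)c3)[C@@H]2CO[Si](C(C)C)(C(C)C)C(C)C | intermediate
22 | bis(benzyl ether) diol | COc1cc(ccc1OCc1ccccc1)[C@@H](O)[C@H]2CO[C@H](c3ccc(OCc4ccccc4)c(OC)c3)[C@@H]2CO | intermediate
23 | CNP0236765.6 | COc1cc([C@@H](O)[C@H]2CO[C@H](c3ccc(O)c(OC)c3)[C@@H]2CO)ccc1O | target

Total step count: 12
Longest linear sequence: 12 steps (from 1 or 2 to 23)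

**Steps most likely to fail**

1. Step 8.
   - Possible failures in radical generation and capture:
     - The activated ester may hydrolyse in the aqueous medium.
     - The cation may lose the C4 proton or be captured by phthalimide instead of water.
     - Radical 16 may leak by β-scission to formaldehyde.
   - Possible failures in facial selectivity at C4:
     - Triplet energy transfer from the photocatalyst may isomerise the styrene and change the facial bias.
     - The C2 aryl group on its own prefers a 2,4-cis closure and works against the C3 group.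
   - Fallback (known chemistry, from acid 13 back to carbinol 19):
     - 13 is coupled in the dark with 1-hydroxypyridine-2(1H)-thione (DCC, CH2Cl2, 0 °C) to the O-acyl thiohydroxamate (Barton ester) F1.
     - Tungsten-lamp irradiation in dilute benzene runs the Barton decarboxylation chain with the same 5-exo closure and transfers the pyridylthio group to the benzylic radical, giving the Cα 2-pyridyl sulfide F2.
     - Thiophilic activation (AgOTf, 2,6-lutidine, acetone–water, 0 °C) ionises the p-alkoxybenzylic C–S bond, and water gives 19.

2. Step 3.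
   - Possible failures:
     - The doubly activated α-carbon may epimerise.
     - Silanol may be lost by β-elimination to a dienoyl imide.
     - The dienolate may react at its γ-carbon.
     - The anti/syn ratio may erode, because the addition is reversible.
   - Fallback (from imide 7 and aldehyde 1 back to aldol 9):
     - 7 is converted with Bu2BOTf and i-Pr2NEt (CH2Cl2, 0 °C) into the dibutylboron (Z)-enolate F3.
     - F3 is added at −78 °C to 1 precomplexed with Et2AlCl.
     - The aldol then runs irreversibly through an open transition state on the same enolate face and gives the anti adduct. A buffered H2O2 work-up releases 9.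

3. Step 10.
   - Possible failure: the oxazaborolidine may not tell the aryl group from the branched oxolanyl group well enough, which lowers facial selectivity, and uncatalysed borane reduction may add to this.
   - Fallback (from ketone 20 back to carbinol 21):
     - Control passes from the catalyst to the substrate by chelation-controlled reduction with Zn(BH4)2 in Et2O at −20 °C.
     - Zinc ties the carbonyl oxygen to O1 in a six-membered chelate, which places C3 on one face.
     - Hydride then enters from the C4–H side, which leads to the (αS)-carbinol.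
     - This fallback makes no new compound (F0).

**Further compounds**
F1 | step 8 | O-acyl thiohydroxamate (Barton ester) of 13 | O=C(CO[C@H](c1ccc(OCc2ccccc2)c(OC)c1)[C@H](CO[Si](C(C)C)(C(C)C)C(C)C)/C=C/c1ccc(OCc2ccccc2)c(OC)c1)ON1C=CC=CC1=S
F2 | step 8 | Cα 2-pyridyl sulfide, both Cα epimers | COc1cc(ccc1OCc1ccccc1)C(Sc1ccccn1)[C@H]2CO[C@H](c3ccc(OCc4ccccc4)c(OC)c3)[C@@H]2CO[Si](C(C)C)(C(C)C)C(C)C
F3 | step 3 | dibutylboron (Z)-enolate of 7 | CCCCB(CCCC)O/C(=C\C=C\c1ccc(OCc2ccccc2)c(OC)c1)N1C(=O)OC[C@@H]1Cc1ccccc1
F0 | step 10 | none | none
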